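The C4–C4a bond of the flavanone (ring C) is cut first, giving an (S)-3-aryl-3-aryloxypropanoic acid; then O1–C2 (to an (R)-benzylic alcohol and 3,5-bis(benzyloxy)phenol), C2–C3 (to a ring B aldehyde and a diazoacetate), the C8–C3' biaryl bond, and the flavone pyranone ring (to a 2'-hydroxychalcone).
Forward, the flavone half is made first with iodine already at C8, ring B is attached by Suzuki–Miyaura coupling, the C2–C3–C4 chain is grown on the ring B aldehyde, ring A of the flavanone arrives as a phenol, and ring C is closed last.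
C2, the only stereocentre, is set as the (R)-carbinol by Ru-catalysed asymmetric transfer hydrogenation and inverted to (S) in a Mitsunobu etherification; no later step makes or breaks a bond at C2.
The closure is possible because ring A of the flavanone (C4a, C5–C8, C8a) is a phloroglucinol ring: in the O1 aryl ether the two carbons ortho to O1 are equivalent about the O1–C8a axis, each is ortho or para to three oxygens, and either one can become C4a.
Benzyl ethers are used throughout, with a benzyl carbonate on O4' that is electron-withdrawing while acid is present; all five are removed in one hydrogenolysis.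

Key step: step 14

Remark on the chemistry: the C8–C3' biaryl bond is taken to rotate freely in the target, so C2 of the flavanone half is the only stereo-element; protected intermediates may show slowly interconverting rotamers that converge on deprotection.
Notation: Fl is the 5,7-bis(benzyloxy)-2-(4-methoxyphenyl)-4-oxo-4H-chromen-8-yl group (the protected flavone half, bonded through C8). Locants C2, C3, C4, C4a, O1 and primed ring B locants refer to the flavanone half.

Step 1
Reactants: 1 2',4',6'-trihydroxyacetophenone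
Product: 2 1-[2,4-bis(benzyloxy)-6-hydroxyphenyl]ethanone
Conditions: BnBr (2.1 equiv), K2CO3, DMF, rt
Reagents that add atoms: benzyl bromide, BrCc1ccccc1
Why: Williamson etherification alkylates the para and one ortho phenoxide, while the remaining ortho hydroxyl is hydrogen-bonded to the acetyl carbonyl and should stay free.

Step 2
Reactants: 2 1-[2,4-bis(benzyloxy)-6-hydroxyphenyl]ethanone
Product: 3 1-[4,6-bis(benzyloxy)-2-hydroxy-3-iodophenyl]ethanone
Conditions: NIS (1.0 equiv), DMF, 0 °C → rt
Reagents that add atoms: N-iodosuccinimide, O=C1CCC(=O)N1I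
Why: Electrophilic aromatic iodination should occur at C3, ortho to the free phenol and less hindered than C5 between two benzyloxy groups, which places iodine at the future C8 of the flavone.

Step 3
Reactants: 3 1-[4,6-bis(benzyloxy)-2-hydroxy-3-iodophenyl]ethanone; 4 4-methoxybenzaldehyde
Product: 5 (E)-1-[4,6-bis(benzyloxy)-2-hydroxy-3-iodophenyl]-3-(4-methoxyphenyl)prop-2-en-1-one
Conditions: KOH (aq.), EtOH/THF, rt
Reagents that add atoms: none
Why: Claisen–Schmidt condensation of the methyl ketone enolate with the non-enolisable aldehyde, followed by dehydration, gives the (E)-enone; aryl iodide and benzyl ethers are inert to hydroxide at room temperature.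

Step 4
Reactants: 5 the 2'-hydroxy-3'-iodochalcone
Product: 7 5,7-bis(benzyloxy)-8-iodo-2-(4-methoxyphenyl)-4H-chromen-4-one, via racemic 8-iodoflavanone 6 (not isolated)
Conditions: I2 (10 mol %), DMSO, 120 °C
Reagents that add atoms: none
Why: Iodine-catalysed oxidative cyclisation of a 2'-hydroxychalcone: oxa-Michael closure gives flavanone 6, which is iodinated alpha to the ketone and loses HI to the flavone, dimethyl sulfoxide reoxidising the iodide.

Step 5
Reactants: 8 4-hydroxy-3-iodobenzaldehyde
Product: 9 3-iodo-4-(methoxymethoxy)benzaldehyde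
Conditions: MOMCl, iPr2NEt, CH2Cl2, 0 °C → rt
Reagents that add atoms: chloromethyl methyl ether, COCCl
Why: O-Alkylation of the acidic phenol gives the methoxymethyl acetal, which masks the phenol through borylation and cross-coupling and can later be removed without touching benzyl ethers.

Step 6
Reactants: 9 3-iodo-4-(methoxymethoxy)benzaldehyde
Product: 10 4-(methoxymethoxy)-3-(4,4,5,5-tetramethyl-1,3,2-dioxaborolan-2-yl)benzaldehyde
Conditions: B2pin2, PdCl2(dppf) (3 mol %), KOAc, 1,4-dioxane, 85 °C
Reagents that add atoms: bis(pinacolato)diboron, CC1(C)OB(OC1(C)C)B1OC(C)(C)C(C)(C)O1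
Why: Miyaura borylation: zerovalent palladium formed from PdCl2(dppf) inserts into the aryl–iodine bond and acetate mediates transmetalation with the diboron, a process that tolerates aldehydes and acetals.

Step 7
Reactants: 7 the 8-iodoflavone; 10 the ring B pinacol boronate
Product: 11 3-Fl-4-(methoxymethoxy)benzaldehyde
Conditions: Pd(OAc)2 (5 mol %), SPhos (10 mol %), K3PO4, toluene/H2O, 90 °C
Reagents that add atoms: none
Why: Suzuki–Miyaura coupling with the bulky, electron-rich SPhos ligand supports oxidative addition of the doubly ortho-substituted iodide and reductive elimination to the tri-ortho-substituted C8–C3' biaryl.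

Step 8
Reactants: 11 3-Fl-4-(methoxymethoxy)benzaldehyde
Product: 12 3-Fl-4-hydroxybenzaldehyde
Conditions: 2 M HCl (aq.), THF, 45 °C
Reagents that add atoms: none
Why: Acid-catalysed acetal hydrolysis: the methoxymethyl group is far more acid-labile than aryl benzyl ethers, so dilute aqueous acid should free only the ring B phenol.

Step 9
Reactants: 12 3-Fl-4-hydroxybenzaldehyde
Product: 13 benzyl 2-Fl-4-formylphenyl carbonate
Conditions: CbzCl, Et3N, DMAP (cat.), CH2Cl2, 0 °C
Reagents that add atoms: benzyl chloroformate, O=C(Cl)OCc1ccccc1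
Why: O-Acylation of the phenol gives a benzyl carbonate, which makes O4' electron-withdrawing for the later acid-mediated steps and is cleavable by the same hydrogenolysis as the benzyl ethers.

Step 10
Reactants: 13 benzyl 2-Fl-4-formylphenyl carbonate; 14 tert-butyl diazoacetate
Product: 15 tert-butyl 3-{4-[(benzyloxycarbonyl)oxy]-3-Fl-phenyl}-3-oxopropanoate
Conditions: SnCl2 (15 mol %), CH2Cl2, rt
Reagents that add atoms: none
Why: Roskamp homologation: the SnCl2-activated aldehyde is attacked by the diazo carbon and the adduct collapses by 1,2-hydride shift with loss of N2 to the β-keto ester, forming C2–C3 under conditions that spare the carbonate, benzyl ethers and flavone.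

Step 11
Reactants: 15 the β-keto ester
Product: 16 tert-butyl (3R)-3-{4-[(benzyloxycarbonyl)oxy]-3-Fl-phenyl}-3-hydroxypropanoate
Conditions: RuCl[(R,R)-TsDPEN](p-cymene) (2 mol %), HCO2H/Et3N (5:2), CH2Cl2, 30 °C
Reagents that add atoms: none
Why: Noyori asymmetric transfer hydrogenation: the Ru hydride of the (R,R)-ligand complex delivers hydride and proton to one face of the aryl ketone through a six-membered transition state in which the aryl group is held against the arene ligand, which for aryl ketones of this type should give the (R)-carbinol; the much less electrophilic flavone carbonyl should not react.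

Step 12
Reactants: 16 the (R)-β-hydroxy ester; 17 3,5-bis(benzyloxy)phenol
Product: 18 tert-butyl (3S)-3-[3,5-bis(benzyloxy)phenoxy]-3-{4-[(benzyloxycarbonyl)oxy]-3-Fl-phenyl}propanoate
Conditions: PPh3, DIAD, toluene, 0 °C → rt
Reagents that add atoms: none
Why: Mitsunobu reaction: the alcohol is activated as an alkoxyphosphonium ion and displaced by the phenoxide of 17 in an SN2 process with inversion, turning the (R)-carbinol into the (S)-configured C2–O1 aryl ether, while the para carbonate and the non-polar solvent disfavour ionisation.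

Step 13
Reactants: 18 the (S)-aryl ether tert-butyl ester
Product: 20 (3S)-3-[3,5-bis(benzyloxy)phenoxy]-3-{4-[(benzyloxycarbonyl)oxy]-3-Fl-phenyl}propanoic acid, via trimethylsilyl ester 19 (not isolated)
Conditions: Me3SiOTf, 2,6-lutidine, CH2Cl2, 0 °C → rt; then aq. NaH2PO4
Reagents that add atoms: none
Why: Silyl triflate-mediated tert-butyl ester cleavage: O-silylation expels the tert-butyl group as isobutene under lutidine buffering and the silyl ester is hydrolysed on work-up, so no protic acid attacks the benzyl ethers or the benzylic ether and no tert-butyl cation persists to alkylate the electron-rich phenoxy ring.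

Step 14
Reactants: 20 the (S)-3-aryl-3-aryloxypropanoic acid
Product: 22 benzyl 4-[(2S)-5,7-bis(benzyloxy)-4-oxochroman-2-yl]-2-Fl-phenyl carbonate, via mixed trifluoroacetic anhydride 21 (not isolated)
Conditions: (CF3CO)2O (1.5 equiv), CH2Cl2, −10 → 0 °C; then cold aq. NaHCO3
Reagents that add atoms: none
Why: Trifluoroacetic anhydride converts acid 20 into mixed anhydride 21, whose acyl carbon (the future C4) is attacked by a carbon ortho to O1 on the 3,5-bis(benzyloxy)phenoxy ring, and loss of a proton and trifluoroacetate gives the aryl ketone; this is an intramolecular Friedel–Crafts acylation of the kind that turns 3-aryloxypropanoic acids into chroman-4-ones. Ring C closes through C4–C4a in a six-membered, 6-exo-trig attack at the acyl carbon, the O1–C2–C3 tether holding the electrophile over the ortho position. No stereocentre is formed: C2 was fixed in step 12 and none of its bonds is made or broken, so the (S) configuration should be carried over unchanged. Regioselectivity is settled by symmetry, since the two carbons ortho to O1 are interchangeable about the O1–C8a axis, each is ortho to O1 and to one benzyloxy group and para to the other, and the carbon para to O1 is out of reach of a three-atom tether. Chemoselectivity rests on this ring being by far the most electron-rich arene present (ring A of the flavone is deactivated by its carbonyl and its only free position, C6, cannot be reached; ring B carries the carbonate) and on ring closure outrunning trifluoroacetylation when a small excess of anhydride is used cold. The step also needs the benzylic C2–O1 bond not to ionise in the acidic medium, which the carbonate para to C1' and the acyl group beta to C2 should secure, so neither racemisation nor loss of the phenol is expected.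

Step 15
Reactants: 22 the (2S)-flavanone–flavone tetrabenzyl ether benzyl carbonate
Product: 23 2,3-dihydropodocarpusflavone A
Conditions: H2 (1 atm), Pd/C (10 %), THF/MeOH, rt
Reagents that add atoms: none
Why: Catalytic hydrogenolysis cleaves the four O-benzyl bonds and the benzyl–oxygen bond of the carbonate (lost as toluene and CO2) under neutral conditions that should leave the base-sensitive C2 stereocentre, the flavone double bond and the methyl ether intact.

Compound list
1 | 2',4',6'-trihydroxyacetophenone | CC(=O)c1c(O)cc(O)cc1O | starting material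
2 | 1-[2,4-bis(benzyloxy)-6-hydroxyphenyl]ethanone | CC(=O)c1c(O)cc(OCc2ccccc2)cc1OCc1ccccc1 | intermediate
3 | 1-[4,6-bis(benzyloxy)-2-hydroxy-3-iodophenyl]ethanone | CC(=O)c1c(O)c(I)c(OCc2ccccc2)cc1OCc1ccccc1 | intermediate
4 | 4-methoxybenzaldehyde | COc1ccc(C=O)cc1 | starting material
5 | (E)-1-[4,6-bis(benzyloxy)-2-hydroxy-3-iodophenyl]-3-(4-methoxyphenyl)prop-2-en-1-one | COc1ccc(/C=C/C(=O)c2c(O)c(I)c(OCc3ccccc3)cc2OCc2ccccc2)cc1 | intermediate
6 | racemic 5,7-bis(benzyloxy)-8-iodo-2-(4-methoxyphenyl)chroman-4-one (not isolated) | COc1ccc(C2CC(=O)c3c(OCc4ccccc4)cc(OCc4ccccc4)c(I)c3O2)cc1 | intermediate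
7 | 5,7-bis(benzyloxy)-8-iodo-2-(4-methoxyphenyl)-4H-chromen-4-one | COc1ccc(-c2cc(=O)c3c(OCc4ccccc4)cc(OCc4ccccc4)c(I)c3o2)cc1 | intermediate
8 | 4-hydroxy-3-iodobenzaldehyde | O=Cc1ccc(O)c(I)c1 | starting material
9 | 3-iodo-4-(methoxymethoxy)benzaldehyde | COCOc1ccc(C=O)cc1I | intermediate
10 | 4-(methoxymethoxy)-3-(4,4,5,5-tetramethyl-1,3,2-dioxaborolan-2-yl)benzaldehyde | COCOc1ccc(C=O)cc1B1OC(C)(C)C(C)(C)O1 | intermediate
11 | 3-[5,7-bis(benzyloxy)-2-(4-methoxyphenyl)-4-oxo-4H-chromen-8-yl]-4-(methoxymethoxy)benzaldehyde | COc1ccc(-c2cc(=O)c3c(OCc4ccccc4)cc(OCc4ccccc4)c(-c4cc(C=O)ccc4OCOC)c3o2)cc1 | intermediate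
12 | 3-[5,7-bis(benzyloxy)-2-(4-methoxyphenyl)-4-oxo-4H-chromen-8-yl]-4-hydroxybenzaldehyde | COc1ccc(-c2cc(=O)c3c(OCc4ccccc4)cc(OCc4ccccc4)c(-c4cc(C=O)ccc4O)c3o2)cc1 | intermediate
13 | benzyl 2-Fl-4-formylphenyl carbonate | COc1ccc(-c2cc(=O)c3c(OCc4ccccc4)cc(OCc4ccccc4)c(-c4cc(C=O)ccc4OC(=O)OCc4ccccc4)c3o2)cc1 | intermediate
14 | tert-butyl diazoacetate | CC(C)(C)OC(=O)C=[N+]=[N-] | starting material
15 | tert-butyl 3-{4-[(benzyloxycarbonyl)oxy]-3-Fl-phenyl}-3-oxopropanoate | COc1ccc(-c2cc(=O)c3c(OCc4ccccc4)cc(OCc4ccccc4)c(-c4cc(C(=O)CC(=O)OC(C)(C)C)ccc4OC(=O)OCc4ccccc4)c3o2)cc1 | intermediate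
16 | tert-butyl (3R)-3-{4-[(benzyloxycarbonyl)oxy]-3-Fl-phenyl}-3-hydroxypropanoate | COc1ccc(-c2cc(=O)c3c(OCc4ccccc4)cc(OCc4ccccc4)c(-c4cc([C@H](O)CC(=O)OC(C)(C)C)ccc4OC(=O)OCc4ccccc4)c3o2)cc1 | intermediate
17 | 3,5-bis(benzyloxy)phenol | Oc1cc(OCc2ccccc2)cc(OCc2ccccc2)c1 | starting material
18 | tert-butyl (3S)-3-[3,5-bis(benzyloxy)phenoxy]-3-{4-[(benzyloxycarbonyl)oxy]-3-Fl-phenyl}propanoate | COc1ccc(-c2cc(=O)c3c(OCc4ccccc4)cc(OCc4ccccc4)c(-c4cc([C@@H](Oc5cc(OCc6ccccc6)cc(OCc6ccccc6)c5)CC(=O)OC(C)(C)C)ccc4OC(=O)OCc4ccccc4)c3o2)cc1 | intermediate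
19 | trimethylsilyl ester of acid 20 (not isolated) | COc1ccc(-c2cc(=O)c3c(OCc4ccccc4)cc(OCc4ccccc4)c(-c4cc([C@@H](Oc5cc(OCc6ccccc6)cc(OCc6ccccc6)c5)CC(=O)O[Si](C)(C)C)ccc4OC(=O)OCc4ccccc4)c3o2)cc1 | intermediate
20 | (3S)-3-[3,5-bis(benzyloxy)phenoxy]-3-{4-[(benzyloxycarbonyl)oxy]-3-Fl-phenyl}propanoic acid | COc1ccc(-c2cc(=O)c3c(OCc4ccccc4)cc(OCc4ccccc4)c(-c4cc([C@@H](Oc5cc(OCc6ccccc6)cc(OCc6ccccc6)c5)CC(=O)O)ccc4OC(=O)OCc4ccccc4)c3o2)cc1 | intermediate
21 | mixed anhydride of acid 20 with trifluoroacetic acid (not isolated) | COc1ccc(-c2cc(=O)c3c(OCc4ccccc4)cc(OCc4ccccc4)c(-c4cc([C@@H](Oc5cc(OCc6ccccc6)cc(OCc6ccccc6)c5)CC(=O)OC(=O)C(F)(F)F)ccc4OC(=O)OCc4ccccc4)c3o2)cc1 | intermediate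
22 | benzyl 4-[(2S)-5,7-bis(benzyloxy)-4-oxochroman-2-yl]-2-Fl-phenyl carbonate | COc1ccc(-c2cc(=O)c3c(OCc4ccccc4)cc(OCc4ccccc4)c(-c4cc([C@@H]5CC(=O)c6c(OCc7ccccc7)cc(OCc7ccccc7)cc6O5)ccc4OC(=O)OCc4ccccc4)c3o2)cc1 | intermediate
23 | 2,3-dihydropodocarpusflavone A | COc1ccc(-c2cc(=O)c3c(O)cc(O)c(-c4cc([C@@H]5CC(=O)c6c(O)cc(O)cc6O5)ccc4O)c3o2)cc1 | target

Total step count: 15. Longest linear sequence: 13 steps (steps 1–4 and 7–15, from 1); the ring B branch (steps 5 and 6) joins at step 7.

Steps most likely to fail

Step 12 (Mitsunobu etherification). The activated alkoxyphosphonium of a β-hydroxy ester may undergo base-induced elimination to the cinnamate, any SN1 leakage at the benzylic carbon would erode the enantiomeric purity, and acyl transfer from the aryl carbonate to the phenoxide could drain material. The fallback removes the acidifying ester from the Mitsunobu substrate by working at the alkene oxidation level; it sets out from aldehyde 13 and returns at acid 20, bypassing steps 10, 11 and 13. Keck allylation of 13 (Bu3SnCH2CH=CH2, (R)-BINOL, Ti(OiPr)4, 4 Å molecular sieves, CH2Cl2, −20 °C) should, by analogy with benzaldehyde-type substrates, give the (R)-homoallylic alcohol F1. Mitsunobu coupling of F1 with phenol 17 (PPh3, DIAD, toluene) should give, with inversion, the (S)-homoallyl aryl ether F2, which has no acidic hydrogen next to the reacting carbon. Lemieux–Johnson cleavage of the terminal alkene (OsO4 cat., NaIO4, 2,6-lutidine, dioxane/H2O) would give the β-aryloxy aldehyde F3, and Pinnick oxidation (NaClO2, NaH2PO4, 2-methyl-2-butene, tBuOH/H2O) would deliver acid 20.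

Step 14 (ring C closure). In the acidic medium the benzylic C2–O1 bond may ionise (loss of configuration at C2 or of the phenol), the peri benzyl ether may be cleaved, or trifluoroacetylation of the phenoxy ring may compete with closure. The fallback closes ring C through O1–C2 under catalyst control instead; it sets out from ketone 2 and aldehyde 13 and returns at 22, bypassing steps 10 to 14. Ketone 2 with Boc2O and DMAP would give 2-acetyl-3,5-bis(benzyloxy)phenyl tert-butyl carbonate F4, and LiN(SiMe3)2 in THF at −78 °C should induce a Baker–Venkataraman-type O-to-C acyl shift to tert-butyl 3-[2,4-bis(benzyloxy)-6-hydroxyphenyl]-3-oxopropanoate F5. Knoevenagel condensation of F5 with 13 (catalytic piperidine and AcOH, toluene, 4 Å molecular sieves) would give the alkylidene β-keto ester F6. A cinchona-alkaloid-derived bifunctional thiourea (the pseudoenantiomer leading to the (2S) series, toluene, −25 °C) should then promote an enantioselective 6-endo-trig oxa-Michael addition of the phenol, giving the (2S)-flavanone-3-carboxylate F7. Warming F7 with TsOH in toluene would remove the tert-butyl ester with decarboxylation and give 22.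

Step 10 (Roskamp homologation). With an aromatic aldehyde the tin-bound adduct may partly rearrange by 1,2-aryl instead of 1,2-hydride shift, or addition may be slow enough for the diazo ester to decompose. The fallback replaces the homologation by addition and oxidation; it sets out from aldehyde 13 and returns at β-keto ester 15. Reformatsky addition (Zn, BrCH2CO2tBu, THF, 0 °C → rt) would give the racemic β-hydroxy ester F8, and Dess–Martin oxidation (CH2Cl2, NaHCO3) would give 15.

Further compounds
F1 | step 12 | benzyl 2-Fl-4-[(1R)-1-hydroxybut-3-en-1-yl]phenyl carbonate | COc1ccc(-c2cc(=O)c3c(OCc4ccccc4)cc(OCc4ccccc4)c(-c4cc([C@H](O)CC=C)ccc4OC(=O)OCc4ccccc4)c3o2)cc1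
F2 | step 12 | benzyl 4-{(1S)-1-[3,5-bis(benzyloxy)phenoxy]but-3-en-1-yl}-2-Fl-phenyl carbonate | COc1ccc(-c2cc(=O)c3c(OCc4ccccc4)cc(OCc4ccccc4)c(-c4cc([C@@H](Oc5cc(OCc6ccccc6)cc(OCc6ccccc6)c5)CC=C)ccc4OC(=O)OCc4ccccc4)c3o2)cc1
F3 | step 12 | benzyl 4-{(1S)-1-[3,5-bis(benzyloxy)phenoxy]-3-oxopropyl}-2-Fl-phenyl carbonate | COc1ccc(-c2cc(=O)c3c(OCc4ccccc4)cc(OCc4ccccc4)c(-c4cc([C@@H](Oc5cc(OCc6ccccc6)cc(OCc6ccccc6)c5)CC=O)ccc4OC(=O)OCc4ccccc4)c3o2)cc1
F4 | step 14 | 2-acetyl-3,5-bis(benzyloxy)phenyl tert-butyl carbonate | CC(=O)c1c(OC(=O)OC(C)(C)C)cc(OCc2ccccc2)cc1OCc1ccccc1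
F5 | step 14 | tert-butyl 3-[2,4-bis(benzyloxy)-6-hydroxyphenyl]-3-oxopropanoate | CC(C)(C)OC(=O)CC(=O)c1c(O)cc(OCc2ccccc2)cc1OCc1ccccc1
F6 | step 14 | tert-butyl 2-[2,4-bis(benzyloxy)-6-hydroxybenzoyl]-3-{4-[(benzyloxycarbonyl)oxy]-3-Fl-phenyl}prop-2-enoate | COc1ccc(-c2cc(=O)c3c(OCc4ccccc4)cc(OCc4ccccc4)c(-c4cc(C=C(C(=O)OC(C)(C)C)C(=O)c5c(O)cc(OCc6ccccc6)cc5OCc5ccccc5)ccc4OC(=O)OCc4ccccc4)c3o2)cc1
F7 | step 14 | tert-butyl (2S)-5,7-bis(benzyloxy)-2-{4-[(benzyloxycarbonyl)oxy]-3-Fl-phenyl}-4-oxochroman-3-carboxylate (C3 epimers) | COc1ccc(-c2cc(=O)c3c(OCc4ccccc4)cc(OCc4ccccc4)c(-c4cc([C@@H]5C(C(=O)OC(C)(C)C)C(=O)c6c(OCc7ccccc7)cc(OCc7ccccc7)cc6O5)ccc4OC(=O)OCc4ccccc4)c3o2)cc1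
F8 | step 10 | racemic tert-butyl 3-{4-[(benzyloxycarbonyl)oxy]-3-Fl-phenyl}-3-hydroxypropanoate | COc1ccc(-c2cc(=O)c3c(OCc4ccccc4)cc(OCc4ccccc4)c(-c4cc(C(O)CC(=O)OC(C)(C)C)ccc4OC(=O)OCc4ccccc4)c3o2)cc1
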